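**Assumption:** the target SMILES has no stereocentre or stereogenic double bond, so the compound is achiral and "single enantiomer" requires no stereocontrol.

## Retrosynthetic overview

1. Target 12 ⇐ global O-debenzylation of the bis(4-benzyloxybenzyl)phenol 11.
2. 11 ⇐ twofold ortho-selective reductive C–H benzylation of bibenzyl phenol 4 with 4-(benzyloxy)benzaldehyde 5, forming both ArCH2–Ar bonds in one pot (proposed new boronic acid / Hantzsch ester cascade).
3. 4 ⇐ hydrogenation of diarylalkyne 3 ⇐ Sonogashira coupling of 3-bromo-5-methoxyphenol 1 with 3-ethynylanisole 2.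
4. No carbocycle is built: the central ring comes from 1, the anisole ring from 2 and both outer phenol rings from 5; only transient 1,3,2-dioxaborin rings form and open during step 3.

## Route

Step 1
Reactants: 1 3-bromo-5-methoxyphenol; 2 1-ethynyl-3-methoxybenzene
Product: 3 3-methoxy-5-[(3-methoxyphenyl)ethynyl]phenol
Conditions: Pd(PPh3)2Cl2 (3 mol%), CuI (5 mol%), Et3N, DMF (degassed), 70 °C
Reagents that add atoms: none
Why: Sonogashira coupling; both oxygen substituents are meta to bromine, so oxidative addition is not retarded, and the free phenol is tolerated under amine base.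

Step 2
Reactants: 3 3-methoxy-5-[(3-methoxyphenyl)ethynyl]phenol
Product: 4 3-methoxy-5-[2-(3-methoxyphenyl)ethyl]phenol
Conditions: H2 (1 atm), 10% Pd/C, EtOAc/MeOH, rt
Reagents that add atoms: none
Why: Heterogeneous catalytic hydrogenation takes the diarylalkyne fully to the bibenzyl, while the phenol, aryl methyl ethers and arenes are inert under these conditions.

Step 3
Reactants: 4 3-methoxy-5-[2-(3-methoxyphenyl)ethyl]phenol; 5 4-(benzyloxy)benzaldehyde (2.4 equiv)
Product: 11 2,6-bis[4-(benzyloxy)benzyl]-3-methoxy-5-[2-(3-methoxyphenyl)ethyl]phenol, via first benzodioxaborin 6 (not isolated), via first o-quinone methide 7 (not isolated), via monobenzylated phenol 8 (not isolated), via second benzodioxaborin 9 (not isolated), via second o-quinone methide 10 (not isolated)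
Conditions: 3,5-(CF3)2C6H3B(OH)2 (20 mol%), (PhO)2P(O)OH (10 mol%), Hantzsch ester (diethyl 2,6-dimethyl-1,4-dihydropyridine-3,5-dicarboxylate, 2.6 equiv), 4 Å MS, PhMe, 90 °C, slow addition of 4
Reagents that add atoms: none
Why: Proposed new method: a boronic-acid-catalysed, twofold ortho-selective transfer-hydrogenative C–H benzylation. The electron-poor arylboronic acid condenses with the phenol OH, binds the aldehyde at boron and delivers it through a six-membered transition state that can only reach the carbons ortho to the phenolic oxygen, giving dioxaborin 6. The doubly benzylic, p-alkoxy-stabilised C–O bond of 6 then fragments under acid (retro-hetero-Diels–Alder) to o-quinone methide 7 and the regenerated boronic acid. The Hantzsch ester reduces 7 by 1,4-hydride transfer but leaves the electron-rich aldehyde untouched, and the freed phenol 8 repeats the cycle at its last ortho C–H via 9 and 10. The reaction stops at 11 because no ortho C–H remains and the position para to OH is never within reach of the template; whichever ortho site reacts first, both orders converge on 11. Closest known reaction types: stoichiometric phenylboronic-acid-templated ortho-hydroxyalkylation of phenols (Nagata-type benzodioxaborin formation) followed by separate reduction, and Brønsted-acid-catalysed Hantzsch ester reduction of o-quinone methides.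

Step 4
Reactants: 11 2,6-bis[4-(benzyloxy)benzyl]-3-methoxy-5-[2-(3-methoxyphenyl)ethyl]phenol
Product: 12 2,6-bis(4-hydroxybenzyl)-3-methoxy-5-[2-(3-methoxyphenyl)ethyl]phenol
Conditions: H2 (1 atm), 10% Pd/C, EtOAc/MeOH, rt
Reagents that add atoms: none
Why: Catalytic hydrogenolysis (O-debenzylation) cleaves only the two aryl benzyl ethers; the aryl methyl ethers, diarylmethane CH2 groups and bibenzyl bridge are stable, and no stereocentre is involved.

## Compound list

1 | 3-bromo-5-methoxyphenol | COc1cc(O)cc(Br)c1 | starting material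
2 | 1-ethynyl-3-methoxybenzene (3-ethynylanisole) | COc1cccc(C#C)c1 | starting material
3 | 3-methoxy-5-[(3-methoxyphenyl)ethynyl]phenol | COc1cccc(C#Cc2cc(O)cc(OC)c2)c1 | intermediate
4 | 3-methoxy-5-[2-(3-methoxyphenyl)ethyl]phenol | COc1cccc(CCc2cc(O)cc(OC)c2)c1 | intermediate
5 | 4-(benzyloxy)benzaldehyde | O=Cc1ccc(OCc2ccccc2)cc1 | starting material
6 | 4-[4-(benzyloxy)phenyl]-2-[3,5-bis(trifluoromethyl)phenyl]-7-methoxy-5-[2-(3-methoxyphenyl)ethyl]-4H-1,3,2-benzodioxaborinine (racemic at C4, transient) | COc1cccc(CCc2cc(OC)cc3OB(c4cc(C(F)(F)F)cc(C(F)(F)F)c4)OC(c4ccc(OCc5ccccc5)cc4)c23)c1 | intermediate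
7 | 6-{[4-(benzyloxy)phenyl]methylidene}-3-methoxy-5-[2-(3-methoxyphenyl)ethyl]cyclohexa-2,4-dien-1-one (exocyclic alkene geometry not defined, transient) | COc1cccc(CCC2=CC(OC)=CC(=O)C2=Cc2ccc(OCc3ccccc3)cc2)c1 | intermediate
8 | 2-[4-(benzyloxy)benzyl]-5-methoxy-3-[2-(3-methoxyphenyl)ethyl]phenol | COc1cccc(CCc2cc(OC)cc(O)c2Cc2ccc(OCc3ccccc3)cc2)c1 | intermediate
9 | 8-[4-(benzyloxy)benzyl]-4-[4-(benzyloxy)phenyl]-2-[3,5-bis(trifluoromethyl)phenyl]-5-methoxy-7-[2-(3-methoxyphenyl)ethyl]-4H-1,3,2-benzodioxaborinine (racemic at C4, transient) | COc1cccc(CCc2cc(OC)c3C(c4ccc(OCc5ccccc5)cc4)OB(c4cc(C(F)(F)F)cc(C(F)(F)F)c4)Oc3c2Cc2ccc(OCc3ccccc3)cc2)c1 | intermediate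
10 | 2-[4-(benzyloxy)benzyl]-6-{[4-(benzyloxy)phenyl]methylidene}-5-methoxy-3-[2-(3-methoxyphenyl)ethyl]cyclohexa-2,4-dien-1-one (exocyclic alkene geometry not defined, transient) | COc1cccc(CCC2=C(Cc3ccc(OCc4ccccc4)cc3)C(=O)C(=Cc3ccc(OCc4ccccc4)cc3)C(OC)=C2)c1 | intermediate
11 | 2,6-bis[4-(benzyloxy)benzyl]-3-methoxy-5-[2-(3-methoxyphenyl)ethyl]phenol | COc1cccc(CCc2cc(OC)c(Cc3ccc(OCc4ccccc4)cc3)c(O)c2Cc2ccc(OCc3ccccc3)cc2)c1 | intermediate
12 | 2,6-bis(4-hydroxybenzyl)-3-methoxy-5-[2-(3-methoxyphenyl)ethyl]phenol (CNP0201265.0) | COc1cccc(CCc2cc(OC)c(Cc3ccc(O)cc3)c(O)c2Cc2ccc(O)cc2)c1 | target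

## Summary

Total step count: 4.
Longest linear sequence: 4 steps (1 → 3 → 4 → 11 → 12).

## Steps most likely to fail, with fallbacks

**Step 3 (proposed new cascade).** Risks are intermolecular capture of the o-quinone methides 7 and 10 by the electron-rich phenol (triarylmethanes), slow boron turnover, and untemplated Friedel–Crafts attack para to OH. The fallback uses known chemistry, sets out from 4, passes through 8 and comes back at 11; it makes each ArCH2–Ar bond by ortho-formylation, aryl Grignard addition and ionic hydrogenation. Magnesium-mediated ortho-specific formylation of 4 (MgCl2, Et3N, paraformaldehyde, MeCN, reflux) gives 2-hydroxy-4-methoxy-6-[2-(3-methoxyphenyl)ethyl]benzaldehyde F1. Addition of commercial 4-(benzyloxy)phenylmagnesium bromide (2.5 equiv, THF, 0 °C) gives racemic 2-{[4-(benzyloxy)phenyl](hydroxy)methyl}-5-methoxy-3-[2-(3-methoxyphenyl)ethyl]phenol F2. Deoxygenation with Et3SiH/TFA (CH2Cl2, 0 °C) gives 8. A second formylation at the only remaining ortho position gives 3-[4-(benzyloxy)benzyl]-2-hydroxy-6-methoxy-4-[2-(3-methoxyphenyl)ethyl]benzaldehyde F3. The same Grignard addition gives racemic 2-[4-(benzyloxy)benzyl]-6-{[4-(benzyloxy)phenyl](hydroxy)methyl}-5-methoxy-3-[2-(3-methoxyphenyl)ethyl]phenol F4, and Et3SiH/TFA then gives 11. If the first formylation goes to the other ortho carbon, the sequence still converges on 11 because both benzyl groups are identical.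

**Step 1 (Sonogashira on a free bromophenol).** Risks are alkyne homocoupling and sluggish coupling of the phenoxide. The fallback sets out from 1 and comes back at 4, bypassing 3 and step 2, by replacing the sp–sp2 coupling with an sp3–sp2 B-alkyl Suzuki–Miyaura coupling. Commercial 1-ethenyl-3-methoxybenzene is hydroborated with 9-BBN (THF, 0 °C to rt) to give 9-[2-(3-methoxyphenyl)ethyl]-9-borabicyclo[3.3.1]nonane F5. This is coupled in the same pot with 1 (Pd(dppf)Cl2, aq K3PO4 3 equiv, THF/DMF, 65 °C) to give 4 directly.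

**Step 4 (global hydrogenolysis).** Risks are catalyst poisoning by traces of the pyridine or boron residues from step 3 and incomplete cleavage of the second benzyl ether. The fallback sets out from 11 and comes back at 12, replacing reductive cleavage by Lewis-acid ether cleavage with a cation scavenger: BCl3 (4 equiv) and pentamethylbenzene (6 equiv) in CH2Cl2 at −78 °C. The scavenger traps the benzyl cations before they can alkylate the electron-rich rings, and the aryl methyl ethers survive at this temperature. No new intermediate is formed.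

## Further compounds

F1 | step 3 | 2-hydroxy-4-methoxy-6-[2-(3-methoxyphenyl)ethyl]benzaldehyde | COc1cccc(CCc2cc(OC)cc(O)c2C=O)c1
F2 | step 3 | 2-{[4-(benzyloxy)phenyl](hydroxy)methyl}-5-methoxy-3-[2-(3-methoxyphenyl)ethyl]phenol (racemic) | COc1cccc(CCc2cc(OC)cc(O)c2C(O)c2ccc(OCc3ccccc3)cc2)c1
F3 | step 3 | 3-[4-(benzyloxy)benzyl]-2-hydroxy-6-methoxy-4-[2-(3-methoxyphenyl)ethyl]benzaldehyde | COc1cccc(CCc2cc(OC)c(C=O)c(O)c2Cc2ccc(OCc3ccccc3)cc2)c1
F4 | step 3 | 2-[4-(benzyloxy)benzyl]-6-{[4-(benzyloxy)phenyl](hydroxy)methyl}-5-methoxy-3-[2-(3-methoxyphenyl)ethyl]phenol (racemic) | COc1cccc(CCc2cc(OC)c(C(O)c3ccc(OCc4ccccc4)cc3)c(O)c2Cc2ccc(OCc3ccccc3)cc2)c1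
F5 | step 1 | 9-[2-(3-methoxyphenyl)ethyl]-9-borabicyclo[3.3.1]nonane | COc1cccc(CCB2C3CCCC2CCC3)c1
F0 | step 4 | none | none
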